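**Retrosynthetic overview**
- Last disconnection: the vicinal C–Br/C–Cl pair of ring B, made in one undirected, face- and site-selective bromochlorination of the ring B trisubstituted alkene (proposed new method).
- The exocyclic methylene comes from a ring A ketone by carbonyl methylenation; ring B and the spiro centre come from a Diels–Alder reaction of a ring A 2-methylidene ketone with a five-carbon diene.
- The 2-methylidene ketone comes from a cyclic β-keto ester whose ester carbon becomes the dienophile CH2.
- Ring A and its C–Br centre come from a stereospecific bromonium cyclisation of an acyclic bromochloro β-keto ester, assembled from a five-carbon allylic alcohol (enantioselective bromochlorination) and an acetoacetate dianion.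
- Order of ring formation: ring A (the ring with the gem-dimethyl group) first, ring B (the ring with Br and Cl) second.

Assumption: in steps 1 and 9 the catalyst antipode that gives the drawn configuration is used (both antipodes are equally accessible).

**Route**

Step 1
Reactants: 1 3-methylbut-2-en-1-ol (prenol)
Product: 2 (2S)-2-bromo-3-chloro-3-methylbutan-1-ol
Conditions: NBS (1.05 equiv), ClTi(OiPr)3 (1.1 equiv), chiral tridentate Schiff-base ligand (salicylaldimine of a 1,1-diaryl amino alcohol, 20 mol %), hexanes, −20 °C
Reagents that add atoms: N-bromosuccinimide O=C1CCC(=O)N1Br; chlorotitanium triisopropoxide CC(C)O[Ti](Cl)(OC(C)C)OC(C)C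
Why: Titanium/Schiff-base-catalysed enantioselective bromochlorination of an allylic alcohol: prenol binds as its titanium alkoxide, NBS forms the bromonium on one enantioface and titanium-bound chloride opens it anti at the tertiary carbon (Markovnikov), which sets the single C–Br stereocentre as S.

Step 2
Reactants: 2 (2S)-2-bromo-3-chloro-3-methylbutan-1-ol
Product: 3 (2S)-2-bromo-3-chloro-3-methylbutyl trifluoromethanesulfonate
Conditions: Tf2O (1.1 equiv), pyridine (1.3 equiv), CH2Cl2, −78 °C
Reagents that add atoms: trifluoromethanesulfonic anhydride O=S(=O)(OS(=O)(=O)C(F)(F)F)C(F)(F)F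
Why: O-Sulfonylation of the primary alcohol at low temperature; the electron-withdrawing β-bromine keeps the primary triflate from ionising and the stereocentre is not touched.

Step 3
Reactants: 3 (2S)-2-bromo-3-chloro-3-methylbutyl trifluoromethanesulfonate; 4 methyl 3-oxobutanoate (methyl acetoacetate)
Product: 6 methyl (6S)-6-bromo-7-chloro-7-methyl-3-oxooctanoate, via methyl acetoacetate dianion 5 (not isolated)
Conditions: 4 (1.5 equiv), NaH then n-BuLi, THF, 0 °C; then 3, −78 → −40 °C; 1 M HCl quench
Reagents that add atoms: none
Why: Weiler dianion γ-alkylation: the more reactive terminal carbanion of 5 displaces the primary triflate by SN2 at −78 °C, faster than elimination, and the C–Br stereocentre is a spectator.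

Step 4
Reactants: 6 methyl (6S)-6-bromo-7-chloro-7-methyl-3-oxooctanoate
Product: 7 methyl (1S,3S)-3-bromo-2,2-dimethyl-6-oxocyclohexane-1-carboxylate
Conditions: (CF3)2CHOH (0.02 M), 23 °C
Reagents that add atoms: none
Why: Solvolytic cation–olefin cyclisation: bromine-assisted ionisation of the tertiary chloride in the ionising, non-nucleophilic solvent gives a configurationally defined bromonium that the enol carbon of the β-keto ester opens at the tertiary carbon through a chair transition state, so the C–Br centre stays S; the enolisable ester-bearing centre settles as the diequatorial 1S epimer and is erased in step 5.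

Step 5
Reactants: 7 methyl (1S,3S)-3-bromo-2,2-dimethyl-6-oxocyclohexane-1-carboxylate
Product: 8 methyl (5S)-5-bromo-2-[tert-butyl(dimethyl)silyl]oxy-6,6-dimethylcyclohex-1-ene-1-carboxylate
Conditions: TBSOTf (1.2 equiv), Et3N (2 equiv), CH2Cl2, 0 °C
Reagents that add atoms: tert-butyldimethylsilyl trifluoromethanesulfonate CC(C)(C)[Si](C)(C)OS(=O)(=O)C(F)(F)F
Why: Soft enolisation and O-silylation of the β-keto ester (Et3N removes the doubly activated proton) gives the conjugated silyl enol ether regioselectively without a free enolate, so the bromide is safe and C–Br is the only stereocentre left.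

Step 6
Reactants: 8 methyl (5S)-5-bromo-2-[tert-butyl(dimethyl)silyl]oxy-6,6-dimethylcyclohex-1-ene-1-carboxylate
Product: 10 (4S)-4-bromo-3,3-dimethyl-2-methylidenecyclohexan-1-one, via silyloxy allylic alcohol 9 (not isolated)
Conditions: iBu2AlH (2.5 equiv), CH2Cl2, −78 → −20 °C; then 1 M HCl, THF, 0 °C
Reagents that add atoms: none
Why: iBu2AlH reduces the vinylogous carbonate ester to allylic alcohol 9, and aqueous acid then ionises this vinylogous hemiacetal and removes the silyl group (Stork–Danheiser-type transposition) to unveil the 2-methylidene ketone; the C–Br centre is untouched.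

Step 7
Reactants: 10 (4S)-4-bromo-3,3-dimethyl-2-methylidenecyclohexan-1-one; 11 isoprene (2-methylbuta-1,3-diene)
Product: 12 (4S,6R)-4-bromo-5,5,9-trimethylspiro[5.5]undec-8-en-1-one
Conditions: 11 (5 equiv), Me2AlCl (20 mol %), CH2Cl2, −40 → 0 °C
Reagents that add atoms: none
Why: Lewis-acid-catalysed Diels–Alder reaction with para regiochemistry (the exocyclic CH2 bonds to C1 of isoprene, so the methyl ends 1,4 to the spiro carbon); the diene adds to the enone face anti to the axial methyl of the neighbouring gem-dimethyl carbon in the bromine-equatorial half-chair, that is trans to Br, which sets the spiro centre (6R here; the same centre is 6S in 13 and 14 only because the CIP priorities change).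

Step 8
Reactants: 12 (4S,6R)-4-bromo-5,5,9-trimethylspiro[5.5]undec-8-en-1-one
Product: 13 (6S,8S)-8-bromo-3,7,7-trimethyl-11-methylidenespiro[5.5]undec-2-ene
Conditions: Cp2TiMe2 (3 equiv), toluene, 65 °C, dark
Reagents that add atoms: dimethyltitanocene C[Ti](C)(C1C=CC=C1)C1C=CC=C1
Why: Petasis carbonyl methylenation through Cp2Ti=CH2 is non-basic and works on hindered, enolisable ketones, so the neopentyl bromide and the ring B alkene survive and no stereocentre is affected.

Step 9
Reactants: 13 (6S,8S)-8-bromo-3,7,7-trimethyl-11-methylidenespiro[5.5]undec-2-ene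
Product: 14 (2S,6S,8S,9S)-2,8-dibromo-9-chloro-1,1,9-trimethyl-5-methylidenespiro[5.5]undecane
Conditions: NBS (1.05 equiv), Me3SiCl (1.1 equiv, slow addition), trans-N-[2-(2,4,6-triisopropylphenylselanyl)-2,3-dihydro-1H-inden-1-yl]-1,1,1-trifluoromethanesulfonamide (10 mol %, antipode chosen for 8S,9S), CH2Cl2, −78 → −20 °C
Reagents that add atoms: N-bromosuccinimide O=C1CCC(=O)N1Br; chlorotrimethylsilane C[Si](C)(C)Cl
Why: Proposed new method: the bulky bifunctional selenide takes up the BrCl made in the flask as a selenium-bound bromenium whose chloride stays hydrogen-bonded to the triflamide N–H; this large Br+ carrier reaches only the more electron-rich ring B trisubstituted alkene (the exocyclic 1,1-disubstituted alkene is less nucleophilic and neopentyl-shielded) and only its open face, anti to the axial ring A carbon that carries the methylidene and syn to the equatorial CMe2 carbon, and the paired chloride then opens the unsymmetrical bromonium anti at the tertiary carbon through a loose, Markovnikov, SN1-like transition state that needs no diaxial geometry, so Br (8S) and Cl (9S) end trans-diequatorial (the only other product of this bromonium, the diaxial tertiary bromide, is the 1,2-halogen-interchange partner of 14 and should drain to it on warming); closest known reaction types are Lewis-base-catalysed bromochlorination of simple alkenes with an N-bromoimide and a latent chloride, chiral selenide-catalysed halocyclisations, and titanium/Schiff-base bromochlorination of allylic alcohols, none of which has been shown to give face and site control on an undirected trisubstituted alkene of a diene.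

**Compound list**
1 | 3-methylbut-2-en-1-ol (prenol) | CC(C)=CCO | starting material
2 | (2S)-2-bromo-3-chloro-3-methylbutan-1-ol | OC[C@H](Br)C(C)(C)Cl | intermediate
3 | (2S)-2-bromo-3-chloro-3-methylbutyl trifluoromethanesulfonate | O=S(=O)(OC[C@H](Br)C(C)(C)Cl)C(F)(F)F | intermediate
4 | methyl 3-oxobutanoate (methyl acetoacetate) | COC(=O)CC(C)=O | starting material
5 | methyl acetoacetate dianion (sodium lithium salt) | [Na+].[Li+].COC(=O)[CH-]C(=O)[CH2-] | intermediate
6 | methyl (6S)-6-bromo-7-chloro-7-methyl-3-oxooctanoate | COC(=O)CC(=O)CC[C@H](Br)C(C)(C)Cl | intermediate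
7 | methyl (1S,3S)-3-bromo-2,2-dimethyl-6-oxocyclohexane-1-carboxylate | COC(=O)[C@@H]1C(=O)CC[C@H](Br)C1(C)C | intermediate
8 | methyl (5S)-5-bromo-2-[tert-butyl(dimethyl)silyl]oxy-6,6-dimethylcyclohex-1-ene-1-carboxylate | COC(=O)C1=C(O[Si](C)(C)C(C)(C)C)CC[C@H](Br)C1(C)C | intermediate
9 | [(5S)-5-bromo-2-[tert-butyl(dimethyl)silyl]oxy-6,6-dimethylcyclohex-1-en-1-yl]methanol | OCC1=C(O[Si](C)(C)C(C)(C)C)CC[C@H](Br)C1(C)C | intermediate
10 | (4S)-4-bromo-3,3-dimethyl-2-methylidenecyclohexan-1-one | C=C1C(=O)CC[C@H](Br)C1(C)C | intermediate
11 | isoprene (2-methylbuta-1,3-diene) | C=CC(C)=C | starting material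
12 | (4S,6R)-4-bromo-5,5,9-trimethylspiro[5.5]undec-8-en-1-one | O=C1CC[C@H](Br)C(C)(C)[C@]12CCC(C)=CC2 | intermediate
13 | (6S,8S)-8-bromo-3,7,7-trimethyl-11-methylidenespiro[5.5]undec-2-ene | C=C1CC[C@H](Br)C(C)(C)[C@]12CCC(C)=CC2 | intermediate
14 | (2S,6S,8S,9S)-2,8-dibromo-9-chloro-1,1,9-trimethyl-5-methylidenespiro[5.5]undecane | C=C1CC[C@H](Br)C(C)(C)[C@]12CC[C@](C)(Cl)[C@@H](Br)C2 | target

**Summary**
Total step count: 9.
Longest linear sequence: 9 steps (1 → 14); 4 and 11 enter as commercial building blocks.

**Three steps most likely to fail**

Step 9 (the proposed new step). Risks are a wrong-face bromonium, attack on the exocyclic alkene, or transannular capture of the cation by that alkene. The fallback uses known chemistry, sets out from 13 and comes back at 14. NBS in THF/water at 0 °C gives the Markovnikov bromohydrin (2S,3S,6S,8S)-2,8-dibromo-3,7,7-trimethyl-11-methylidenespiro[5.5]undecan-3-ol F1, which can be freed from any diastereomer by chromatography. HCl (2 M in Et2O) in CH2Cl2 at −20 °C then exchanges the tertiary hydroxyl for chloride with retention, because the neighbouring bromine assists ionisation and chloride reopens the same bromonium at the tertiary carbon.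

Step 4. Risks are O-cyclisation through the enol oxygen or sluggish ionisation. The fallback sets out from 6 and comes back at 7. TBSOTf/Et3N (CH2Cl2, 0 °C) converts 6 into the silyl enol ether methyl (2Z,6S)-6-bromo-3-[tert-butyl(dimethyl)silyl]oxy-7-chloro-7-methyloct-2-enoate F2. SnCl4 in CH2Cl2 at −78 °C then abstracts the tertiary chloride (again bromine-assisted) and the enol silane carbon is tert-alkylated intramolecularly (Reetz-type alkylation) with loss of the silyl group as its chloride.

Step 3. Risks are elimination or attack at halogen by the strongly basic dianion on the β-bromo triflate. The fallback sets out from 3 and comes back at 6. Allylmagnesium bromide with catalytic Li2CuCl4 (THF, −78 → −30 °C) couples at the primary triflate to give (5S)-5-bromo-6-chloro-6-methylhept-1-ene F3. Ozonolysis (O3, CH2Cl2, −78 °C; then PPh3) gives (4S)-4-bromo-5-chloro-5-methylhexanal F4. Roskamp homologation with methyl diazoacetate and catalytic SnCl2 (CH2Cl2, 23 °C) then delivers β-keto ester 6.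

**Further compounds**
F1 | step 9 | (2S,3S,6S,8S)-2,8-dibromo-3,7,7-trimethyl-11-methylidenespiro[5.5]undecan-3-ol | C=C1CC[C@H](Br)C(C)(C)[C@]12CC[C@](C)(O)[C@@H](Br)C2
F2 | step 4 | methyl (2Z,6S)-6-bromo-3-[tert-butyl(dimethyl)silyl]oxy-7-chloro-7-methyloct-2-enoate | COC(=O)/C=C(O[Si](C)(C)C(C)(C)C)/CC[C@H](Br)C(C)(C)Cl
F3 | step 3 | (5S)-5-bromo-6-chloro-6-methylhept-1-ene | C=CCC[C@H](Br)C(C)(C)Cl
F4 | step 3 | (4S)-4-bromo-5-chloro-5-methylhexanal | O=CCC[C@H](Br)C(C)(C)Cl
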